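## Retrosynthetic overview
1. The C5–OH bond is cut last. It is made by ketone-directed C–H oxygenation of the 5-unsubstituted 6,7,8-trimethoxyflavonol, and the same acidic pot frees the 4'-OH.
2. Ring C is cut at O1–C2 and C3–OH, which are made by Algar–Flynn–Oyamada oxidative cyclisation of a 2'-hydroxy-3',4',5'-trimethoxychalcone. Keeping C6' (later C5) as C–H avoids the aurone pathway of 6'-oxygenated chalcones.
3. The chalcone comes from a Claisen–Schmidt condensation of 2'-hydroxy-3',4',5'-trimethoxyacetophenone with 4-tert-butoxybenzaldehyde, run in the same pot.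
4. The acetophenone comes from ortho-acylation of 2,3,4-trimethoxyphenol, which is made by Dakin oxidation of bulk 2,3,4-trimethoxybenzaldehyde.
5. Ring order: rings A and B are bought, ring C is the only ring formed (step 3), and the last oxygen goes onto ring A afterwards (step 4).

Assumption: the target is a flat, achiral flavonol with no stereocentre, so there is no enantiomer to select. The only stereo-element on the way is the E alkene of the chalcone intermediate, which is consumed in the same pot.

## Route

Step 1
Reactants: 1 2,3,4-trimethoxybenzaldehyde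
Product: 3 2,3,4-trimethoxyphenol, via aryl formate 2 (not isolated)
Conditions: 30% H2O2 (1.3 equiv), H2SO4 (cat.), MeOH, rt, 3 h
Reagents that add atoms: hydrogen peroxide, OO
Why: Acid-catalysed Dakin oxidation (Baeyer–Villiger-type aryl migration in the peroxyhemiacetal) is fast for an aldehyde with ortho and para methoxy groups, methanol cleaves formate 2 in the flask, and no stereocentre is formed.

Step 2
Reactants: 3 2,3,4-trimethoxyphenol
Product: 4 2'-hydroxy-3',4',5'-trimethoxyacetophenone
Conditions: AcOH (5 equiv), BF3·OEt2 (3 equiv), 85 °C, 3 h; then H2O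
Reagents that add atoms: acetic acid, CC(=O)O
Why: In this Friedel–Crafts/Fries-type ortho-acylation, C6 is ortho to the OH and para to the 3-OMe, boron chelation between phenol oxygen and new ketone makes the ortho-hydroxyketone the thermodynamic sink, and no methoxy group sits next to the ketone to be cleaved.

Step 3
Reactants: 4 2'-hydroxy-3',4',5'-trimethoxyacetophenone; 5 4-tert-butoxybenzaldehyde
Product: 7 2-(4-tert-butoxyphenyl)-3-hydroxy-6,7,8-trimethoxy-4H-chromen-4-one, via chalcone 6 (not isolated)
Conditions: NaOH (5 M aq, 6 equiv), EtOH, rt, 20 h; then 30% H2O2 (5 equiv), 0 °C to rt, 4 h; 1 M HCl to pH 5 at 0 °C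
Reagents that add atoms: hydrogen peroxide, OO
Why: Claisen–Schmidt condensation gives E-chalcone 6, and the Algar–Flynn–Oyamada reaction (hydroperoxide attack on the enone, closure by the 2'-phenoxide to form O1–C2, further oxidation) gives the flavonol rather than the aurone because C6' is unsubstituted, while the base-stable tert-butyl ether keeps ring B from becoming a phenoxide that would deactivate the enone.

Step 4
Reactants: 7 2-(4-tert-butoxyphenyl)-3-hydroxy-6,7,8-trimethoxy-4H-chromen-4-one
Product: 10 3,5,4'-trihydroxy-6,7,8-trimethoxyflavone, via bis(trifluoroacetate) 8 (not isolated), via tris(trifluoroacetate) 9 (not isolated)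
Conditions: (a) TFA/TFAA 3:1, rt, 1 h, volatiles stripped; (b) [RuCl2(p-cymene)]2 (5 mol %), PhI(OCOCF3)2 (1.3 equiv), fresh TFA/TFAA 3:1, 70 °C, 6 h; (c) evaporate, THF/H2O, rt
Reagents that add atoms: [bis(trifluoroacetoxy)iodo]benzene PhI(OCOCF3)2, FC(F)(F)C(=O)OI(OC(=O)C(F)(F)F)c1ccccc1 (source of the C5 oxygen); trifluoroacetic anhydride, O=C(OC(=O)C(F)(F)F)C(F)(F)F (its acyl groups stay in 8 and 9 only)
Why: Proposed new method: TFA/TFAA first exchanges the tert-butyl ether and caps the 3-OH, so 8 has no free OH, which blocks 3-O/4-O chelation of the metal and oxidation of the enol and phenol by trivalent iodine; the C4 ketone, the only good donor left, then directs carboxylate-assisted cycloruthenation by divalent ruthenium at the peri C5–H (five-membered ruthenacycle, helped by the electron-rich ring A, whose only C–H this is, so even an uncatalysed radical-cation pathway would end at the same carbon); PhI(OCOCF3)2 oxidises the metallacycle to tetravalent ruthenium, and C–O reductive elimination gives 9, whose ester resists over-oxidation until water frees all three OH groups; the closest known reaction type is ruthenium- or palladium-catalysed ketone-directed ortho C–H hydroxylation of aryl ketones and C5 hydroxylation of simple flavones and chromones, which has not been shown on a 3-oxygenated flavone with free or acid-labile OH groups, with in-flask self-masking, or at a C–H flanked by a methoxy group in a 6,7,8-trimethoxy ring; no stereocentre is formed.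

## Compound list
1 | 2,3,4-trimethoxybenzaldehyde | COc1ccc(C=O)c(OC)c1OC | starting material
2 | 2,3,4-trimethoxyphenyl formate | COc1ccc(OC=O)c(OC)c1OC | intermediate
3 | 2,3,4-trimethoxyphenol | COc1ccc(O)c(OC)c1OC | intermediate
4 | 2'-hydroxy-3',4',5'-trimethoxyacetophenone, 1-(2-hydroxy-3,4,5-trimethoxyphenyl)ethan-1-one | CC(=O)c1cc(OC)c(OC)c(OC)c1O | intermediate
5 | 4-tert-butoxybenzaldehyde | CC(C)(C)Oc1ccc(C=O)cc1 | starting material
6 | (E)-3-(4-tert-butoxyphenyl)-1-(2-hydroxy-3,4,5-trimethoxyphenyl)prop-2-en-1-one | COc1cc(C(=O)/C=C/c2ccc(OC(C)(C)C)cc2)c(O)c(OC)c1OC | intermediate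
7 | 2-(4-tert-butoxyphenyl)-3-hydroxy-6,7,8-trimethoxy-4H-chromen-4-one | COc1cc2c(=O)c(O)c(-c3ccc(OC(C)(C)C)cc3)oc2c(OC)c1OC | intermediate
8 | 6,7,8-trimethoxyflavone-3,4'-diyl bis(trifluoroacetate) | COc1cc2c(=O)c(OC(=O)C(F)(F)F)c(-c3ccc(OC(=O)C(F)(F)F)cc3)oc2c(OC)c1OC | intermediate
9 | 6,7,8-trimethoxyflavone-3,5,4'-triyl tris(trifluoroacetate) | COc1c(OC)c(OC(=O)C(F)(F)F)c2c(=O)c(OC(=O)C(F)(F)F)c(-c3ccc(OC(=O)C(F)(F)F)cc3)oc2c1OC | intermediate
10 | 3,5,4'-trihydroxy-6,7,8-trimethoxyflavone | COc1c(OC)c(O)c2c(=O)c(O)c(-c3ccc(O)cc3)oc2c1OC | target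

## Step count and risks
Total step count: 4. Longest linear sequence: 4 (1 → 3 → 4 → 7 → 10).

Three steps most likely to fail:

**1. Step 4 (the new step).**
- Risks: cycloruthenation next to the 6-OMe group may be slow, and PhI(OCOCF3)2 may oxidise ring A by electron transfer.
- Freed 10 can also be oxidised to the 5,8-quinone if oxidant is still present when water is added, so any excess is destroyed first with a little Me2S.
- The fallback uses known chemistry only. It sets out from 8 and comes back at 10.
- NBS (1.05 equiv) is added to the TFA solution of 8 at rt. Ring A has one free position, and the two trifluoroacetates switch off ring B and C3. Electrophilic bromination therefore gives 5-bromo-6,7,8-trimethoxyflavone-3,4'-diyl bis(trifluoroacetate) F1.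
- The crude bromide is heated with NaOMe and CuBr in DMF/MeOH (110 °C, argon). This Ullmann-type methoxylation is routine on bromoflavones and on 2-bromo-3,4,5-trimethoxyarenes, and it cleaves the esters in the same pot to give 3,4'-dihydroxy-5,6,7,8-tetramethoxyflavone F2.
- BCl3 (CH2Cl2, −20 °C) then removes only the methyl group peri to the ketone and gives 10.

**2. Step 2.**
- Risk: some acylation at C5 (para to the 2-OMe) instead of C6, or incomplete O-to-C acyl transfer.
- The fallback sets out from 3 and comes back at 4.
- Compound 3 is methylated (MeI, K2CO3, acetone) to 1,2,3,4-tetramethoxybenzene F3. Its two free positions are equivalent, so the regiochemistry cannot go wrong.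
- AcCl/AlCl3 (CH2Cl2, 0 °C) gives 1-(2,3,4,5-tetramethoxyphenyl)ethan-1-one F4.
- BCl3 (CH2Cl2, −78 to 0 °C) cleaves only the methoxy group ortho to the ketone by chelation control and gives 4.

**3. Step 3.**
- Risk: alkaline peroxide may degrade the electron-rich phenoxide or cleave the flavonol once formed, which would lower the yield of the one-pot sequence.
- The fallback avoids alkaline peroxide. It sets out from 6 and comes back at 7.
- Step 3 is stopped before the peroxide is added, and chalcone 6 is isolated.
- Chalcone 6 is dehydrogenated and cyclised with DDQ in refluxing dioxane, neutral conditions that spare the tert-butyl ether, to 2-(4-tert-butoxyphenyl)-6,7,8-trimethoxy-4H-chromen-4-one F5.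
- C3 lithiation (LDA, THF, −78 °C) and a B(OMe)3 quench give dimethyl [2-(4-tert-butoxyphenyl)-6,7,8-trimethoxy-4-oxo-4H-chromen-3-yl]boronate F6.
- Oxidation in the same flask (AcOH, 30% H2O2, 0 °C to rt) gives 7.

## Further compounds
F1 | step 4 | 5-bromo-6,7,8-trimethoxyflavone-3,4'-diyl bis(trifluoroacetate) | COc1c(OC)c(Br)c2c(=O)c(OC(=O)C(F)(F)F)c(-c3ccc(OC(=O)C(F)(F)F)cc3)oc2c1OC
F2 | step 4 | 3,4'-dihydroxy-5,6,7,8-tetramethoxyflavone | COc1c(OC)c(OC)c2c(=O)c(O)c(-c3ccc(O)cc3)oc2c1OC
F3 | step 2 | 1,2,3,4-tetramethoxybenzene | COc1ccc(OC)c(OC)c1OC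
F4 | step 2 | 1-(2,3,4,5-tetramethoxyphenyl)ethan-1-one | CC(=O)c1cc(OC)c(OC)c(OC)c1OC
F5 | step 3 | 2-(4-tert-butoxyphenyl)-6,7,8-trimethoxy-4H-chromen-4-one | COc1cc2c(=O)cc(-c3ccc(OC(C)(C)C)cc3)oc2c(OC)c1OC
F6 | step 3 | dimethyl [2-(4-tert-butoxyphenyl)-6,7,8-trimethoxy-4-oxo-4H-chromen-3-yl]boronate | COB(OC)c1c(-c2ccc(OC(C)(C)C)cc2)oc2c(OC)c(OC)c(OC)cc2c1=O
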